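## Retrosynthetic overview

- Last bond: the exocyclic amidine C–N bond, giving the free 2-aminoimidazole (naamine-type amine) and 1-methylparabanic acid. The trione ring is bought intact.
- Key bond: imidazole C5–CH2, giving the C5-unsubstituted 2-amino-1-methyl-4-(4-methoxybenzyl)imidazole, one CH2 unit (an iminium salt) and C2v-symmetric 2,3-dimethoxyhydroquinone. Mono-aminomethylation desymmetrises the hydroquinone, and the derived dearomatised o-quinone methide is captured by imidazole C5.
- Imidazole ring: from an N-methyl-N-(3-arylpropargyl)guanidine by 5-exo-dig hydroamination and aromatisation. The guanidine comes from the arylpropargylamine and cyanamide; the aryl–alkyne bond comes from 4-iodoanisole and N-methylpropargylamine (Sonogashira).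
- Ring order: the imidazole is the only ring built (step 2). The anisole, hydroquinone and imidazolidinetrione rings come from the starting materials.

Assumption: naamidine E as drawn has no stereocentre, axis or stereogenic double bond, so no enantioselective step is needed; 2,3-dimethoxybenzene-1,4-diol and 1-methylparabanic acid are taken as catalogue compounds.

## Route

Step 1
Reactants: 1 4-iodoanisole (1-iodo-4-methoxybenzene); 2 N-methylprop-2-yn-1-amine (N-methylpropargylamine)
Product: 3 3-(4-methoxyphenyl)-N-methylprop-2-yn-1-amine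
Conditions: PdCl2(PPh3)2 (2 mol %), CuI (4 mol %), Et3N (3 equiv), degassed THF, rt → 45 °C
Reagents that add atoms: none
Why: Sonogashira coupling: Pd(0) inserts into the aryl C–I bond and the copper acetylide of 2 transmetalates, forming the aryl–alkyne bond with the free secondary amine tolerated; no stereocentre is formed.

Step 2
Reactants: 3 3-(4-methoxyphenyl)-N-methylprop-2-yn-1-amine
Product: 6 4-[(4-methoxyphenyl)methyl]-1-methyl-1H-imidazol-2-amine, via 1-[3-(4-methoxyphenyl)prop-2-yn-1-yl]-1-methylguanidine 4 (not isolated), via (4Z)-4-[(4-methoxyphenyl)methylidene]-1-methylimidazolidin-2-imine 5 (not isolated)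
Conditions: (i) HCl (1.0 equiv, 4 M in dioxane), H2NCN (2 equiv), EtOH, 80 °C; (ii) NaOEt (2.5 equiv), EtOH, 78 °C
Reagents that add atoms: cyanamide, NC#N
Why: Guanylation of the secondary ammonium salt with cyanamide gives 4 (as its hydrochloride); its free base undergoes 5-exo-dig intramolecular hydroamination of the aryl alkyne (anti addition, Z-alkene 5) and base-mediated 1,3-prototropy aromatises the ring, so N-methyl can only become N1 and the arylmethyl group can only sit at C4; no stereocentre remains.

Step 3
Reactants: 6 4-[(4-methoxyphenyl)methyl]-1-methyl-1H-imidazol-2-amine (1.0 equiv); 7 2,3-dimethoxybenzene-1,4-diol (1.5 equiv)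
Product: 10 5-({2-amino-4-[(4-methoxyphenyl)methyl]-1-methyl-1H-imidazol-5-yl}methyl)-2,3-dimethoxybenzene-1,4-diol, via 5-[(dimethylamino)methyl]-2,3-dimethoxybenzene-1,4-diol 8 (not isolated), via 4-hydroxy-2,3-dimethoxy-6-methylidenecyclohexa-2,4-dien-1-one 9 (not isolated)
Conditions: (i) 7, CH2=NMe2+ I− (1.2 equiv), i-Pr2NEt (1.2 equiv), degassed DMF, 0 °C → rt, Ar; (ii) add 6, 100 °C, Ar
Reagents that add atoms: N,N-dimethylmethyleneiminium iodide (Eschenmoser's salt), C=[N+](C)C.[I-]
Why: Proposed new method: ortho-aminomethylation (Mannich reaction) at one of the two equivalent C–H positions of C2v-symmetric 7 gives 8, which on heating loses Me2NH to the dearomatised o-quinone methide 9; its exocyclic CH2 is attacked by the enamine-like C5 of 6 (the only free imidazole carbon) and proton loss re-aromatises both rings, giving the 2,5-dihydroxy-3,4-dimethoxybenzyl pattern whichever equivalent position reacted, while N-adducts of 9 are themselves Mannich bases and revert so the irreversible C–C adduct accumulates; the closest known reaction types are the alkylation of indoles and other π-excessive heteroarenes by phenolic Mannich bases via o-quinone methides (Michael-type addition) and the C4/C5 reactions of 2-aminoimidazoles with aldehydes and iminium ions; no stereocentre is formed.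

Step 4
Reactants: 10 5-({2-amino-4-[(4-methoxyphenyl)methyl]-1-methyl-1H-imidazol-5-yl}methyl)-2,3-dimethoxybenzene-1,4-diol; 11 1-methylimidazolidine-2,4,5-trione (1-methylparabanic acid)
Product: 15 naamidine E, 4-({5-[(2,5-dihydroxy-3,4-dimethoxyphenyl)methyl]-4-[(4-methoxyphenyl)methyl]-1-methyl-1H-imidazol-2-yl}amino)-1-methyl-1H-imidazole-2,5-dione, via 1-methyl-4-[(trimethylsilyl)oxy]-1H-imidazole-2,5-dione 12 (not isolated), via 5-{[3,4-dimethoxy-2,5-bis(trimethylsilyloxy)phenyl]methyl}-4-[(4-methoxyphenyl)methyl]-1-methyl-1H-imidazol-2-amine 13 (not isolated), via 4-[(5-{[3,4-dimethoxy-2,5-bis(trimethylsilyloxy)phenyl]methyl}-4-[(4-methoxyphenyl)methyl]-1-methyl-1H-imidazol-2-yl)amino]-1-methyl-1H-imidazole-2,5-dione 14 (not isolated)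
Conditions: 11, BSA (1.5 equiv), MeCN, 80 °C; then 10 + BSA (2.5 equiv), PhMe, 110 °C, Ar; then THF/H2O, citric acid (cat.), rt
Reagents that add atoms: N,O-bis(trimethylsilyl)acetamide (BSA), CC(=N[Si](C)(C)C)O[Si](C)(C)C (supplies the Me3Si groups of 12–14 only; none remains in 15)
Why: Silyl-imidate (lactim ether) activation of the single N–H lactam of 11, then addition–elimination by the exocyclic 2-NH2 at C4 with loss of trimethylsilanol (the classical amidine-forming naamidine endgame), while the phenols are masked in situ as TMS ethers and freed on aqueous work-up; no stereocentre is formed.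

## Compound list

1 | 4-iodoanisole | COc1ccc(I)cc1 | starting material
2 | N-methylprop-2-yn-1-amine | CNCC#C | starting material
3 | 3-(4-methoxyphenyl)-N-methylprop-2-yn-1-amine | CNCC#Cc1ccc(OC)cc1 | intermediate
4 | 1-[3-(4-methoxyphenyl)prop-2-yn-1-yl]-1-methylguanidine (formed as hydrochloride, not isolated) | CN(CC#Cc1ccc(OC)cc1)C(N)=N | intermediate
5 | (4Z)-4-[(4-methoxyphenyl)methylidene]-1-methylimidazolidin-2-imine (not isolated) | CN1C/C(=C/c2ccc(OC)cc2)NC1=N | intermediate
6 | 4-[(4-methoxyphenyl)methyl]-1-methyl-1H-imidazol-2-amine | COc1ccc(Cc2cn(C)c(N)n2)cc1 | intermediate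
7 | 2,3-dimethoxybenzene-1,4-diol | COc1c(O)ccc(O)c1OC | starting material
8 | 5-[(dimethylamino)methyl]-2,3-dimethoxybenzene-1,4-diol (not isolated) | CN(C)Cc1cc(O)c(OC)c(OC)c1O | intermediate
9 | 4-hydroxy-2,3-dimethoxy-6-methylidenecyclohexa-2,4-dien-1-one (not isolated) | C=C1C=C(O)C(OC)=C(OC)C1=O | intermediate
10 | 5-({2-amino-4-[(4-methoxyphenyl)methyl]-1-methyl-1H-imidazol-5-yl}methyl)-2,3-dimethoxybenzene-1,4-diol | COc1ccc(Cc2nc(N)n(C)c2Cc2cc(O)c(OC)c(OC)c2O)cc1 | intermediate
11 | 1-methylimidazolidine-2,4,5-trione (1-methylparabanic acid) | CN1C(=O)NC(=O)C1=O | starting material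
12 | 1-methyl-4-[(trimethylsilyl)oxy]-1H-imidazole-2,5-dione (not isolated) | CN1C(=O)N=C(O[Si](C)(C)C)C1=O | intermediate
13 | bis-O-TMS ether of 10 (not isolated) | COc1ccc(Cc2nc(N)n(C)c2Cc2cc(O[Si](C)(C)C)c(OC)c(OC)c2O[Si](C)(C)C)cc1 | intermediate
14 | bis-O-TMS ether of naamidine E (not isolated) | COc1ccc(Cc2nc(NC3=NC(=O)N(C)C3=O)n(C)c2Cc2cc(O[Si](C)(C)C)c(OC)c(OC)c2O[Si](C)(C)C)cc1 | intermediate
15 | naamidine E | COc1ccc(Cc2nc(NC3=NC(=O)N(C)C3=O)n(C)c2Cc2cc(O)c(OC)c(OC)c2O)cc1 | target

## Step count and risks

Total step count: 4. Longest linear sequence: 4 steps (1 → 3 → 6 → 10 → 15); 2, 7 and 11 are bought.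

Steps most likely to fail, most risky first:

**Step 3.** Three things can go wrong. Compound 7 can be aminomethylated at both free positions. The o-quinone methide 9 can relax by proton shift to its quinone tautomer (2,3-dimethoxy-5-methyl-1,4-benzoquinone) before C5 of 6 captures it. The hydroquinones can air-oxidise in the basic medium. The fallback reverses the polarity; it sets out from 6 (with 7 as partner) and comes back at 10. Compound 6 is aminomethylated at C5 with Eschenmoser's salt (MeCN, rt) to the gramine-type Mannich base 5-[(dimethylamino)methyl]-4-[(4-methoxyphenyl)methyl]-1-methyl-1H-imidazol-2-amine F1. F1 is then warmed with 3 equiv of 7 and MsOH (1 equiv) in HFIP at 50 °C. Loss of Me2NH, pushed by the 2-aminoimidazole, gives a 2-amino-azafulvenium ion that alkylates 7 at the carbon ortho to OH and para to OMe (Friedel–Crafts), giving 10. The acidic medium suppresses hydroquinone oxidation and 9 is never formed.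

**Step 2.** The unprotected guanidine may cyclise sluggishly, and cyanamide may oligomerise under the basic second stage. The fallback uses a protected guanidine and π-acid catalysis; it sets out from 3 and comes back at 6. Compound 3 is guanylated with N,N'-di-Boc-1H-pyrazole-1-carboxamidine (THF, rt) to tert-butyl N-[(tert-butoxycarbonylamino){[3-(4-methoxyphenyl)prop-2-yn-1-yl](methyl)amino}methylidene]carbamate F2. AgNO3 (15 mol %, MeCN, rt) then closes the ring by 5-exo-dig attack of the Boc-bearing nitrogen, giving tert-butyl (5Z)-2-[(tert-butoxycarbonyl)imino]-5-[(4-methoxyphenyl)methylidene]-3-methylimidazolidine-1-carboxylate F3. TFA/CH2Cl2 (rt) removes both Boc groups, and the freed ene-guanidine aromatises to 6.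

**Step 4.** Transient TMS protection of the hydroquinone may be incomplete, or the electron-rich ring may degrade at 110 °C, giving low conversion to the amidine. The fallback uses discrete protection; it sets out from 10 and comes back at 15. Compound 10 is silylated (TBSCl, imidazole, DMF, rt) to 5-{[2,5-bis(tert-butyldimethylsilyloxy)-3,4-dimethoxyphenyl]methyl}-4-[(4-methoxyphenyl)methyl]-1-methyl-1H-imidazol-2-amine F4. F4 is condensed with 11 under the same silyl-imidate conditions (BSA, MeCN then PhMe, 110 °C) to 4-[(5-{[2,5-bis(tert-butyldimethylsilyloxy)-3,4-dimethoxyphenyl]methyl}-4-[(4-methoxyphenyl)methyl]-1-methyl-1H-imidazol-2-yl)amino]-1-methyl-1H-imidazole-2,5-dione F5. F5 is purified as a stable, non-oxidisable compound and desilylated with TBAF/AcOH (THF, 0 °C, Ar) to give 15.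

## Further compounds

F1 | step 3 | 5-[(dimethylamino)methyl]-4-[(4-methoxyphenyl)methyl]-1-methyl-1H-imidazol-2-amine | COc1ccc(Cc2nc(N)n(C)c2CN(C)C)cc1
F2 | step 2 | tert-butyl N-[(tert-butoxycarbonylamino){[3-(4-methoxyphenyl)prop-2-yn-1-yl](methyl)amino}methylidene]carbamate | CN(CC#Cc1ccc(OC)cc1)C(=NC(=O)OC(C)(C)C)NC(=O)OC(C)(C)C
F3 | step 2 | tert-butyl (5Z)-2-[(tert-butoxycarbonyl)imino]-5-[(4-methoxyphenyl)methylidene]-3-methylimidazolidine-1-carboxylate | CN1C/C(=C/c2ccc(OC)cc2)N(C(=O)OC(C)(C)C)C1=NC(=O)OC(C)(C)C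
F4 | step 4 | 5-{[2,5-bis(tert-butyldimethylsilyloxy)-3,4-dimethoxyphenyl]methyl}-4-[(4-methoxyphenyl)methyl]-1-methyl-1H-imidazol-2-amine | COc1ccc(Cc2nc(N)n(C)c2Cc2cc(O[Si](C)(C)C(C)(C)C)c(OC)c(OC)c2O[Si](C)(C)C(C)(C)C)cc1
F5 | step 4 | 4-[(5-{[2,5-bis(tert-butyldimethylsilyloxy)-3,4-dimethoxyphenyl]methyl}-4-[(4-methoxyphenyl)methyl]-1-methyl-1H-imidazol-2-yl)amino]-1-methyl-1H-imidazole-2,5-dione | COc1ccc(Cc2nc(NC3=NC(=O)N(C)C3=O)n(C)c2Cc2cc(O[Si](C)(C)C(C)(C)C)c(OC)c(OC)c2O[Si](C)(C)C(C)(C)C)cc1
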